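I counted time constants.

common to all: Sbt 0.050 M

| charge | Ptn | Kat | temperature | remark | time |
|---|---|---|---|---|---|
| summer | 0.10 M | 38 µM | 55 °C | run made earlier |  |
| dusk | 0.10 M | 81 µM | 75 °C | run made earlier |  |
| dawn | 0.10 M | 160 µM | 55 °C | run made earlier |  |
| Friday's | 0.100 M | 50 µM |  | at 60 °C until 12 h, from then on at 90 °C | 40 h |
| Tuesday's | 0.100 M | 150 µM |  | at 60 °C throughout | 60 h |

| run | time / h | Pdt / % |
|---|---|---|
| summer | 2.00 | 6 |
| summer | 5.00 | 11 |
| summer | 10.0 | 18 |
| summer | 15.0 | 22 |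
| summer | 20.0 | 30 |
| dusk | 0.667 | 7 |
| dusk | 1.33 | 11 |
| dusk | 3.00 | 25 |
| dusk | 5.00 | 38 |
| dusk | 10.0 | 60 |
| dawn | 1.50 | 9 |
| dawn | 3.00 | 21 |
| dawn | 6.00 | 36 |
| dawn | 10.0 | 52 |
| dawn | 20.0 | 80 |

(readings scatter by 2 percentage points)

- what may be going on: Imd4 <-> Kat + Pdt; Sbt + Kat -> Imd; Ptn + Imd <-> Imd2; Imd3 -> Imd4; Imd2 <-> Byp + Imd3

* which one finishes higher in amount of Pdt, in percent of the Sbt charged ("neither" within 2 percentage points) (Friday's / Tuesday's / neither)
* amount of Pdt at the end, in percent of the Sbt charged, Friday's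
* amount of Pdt at the end, in percent of the Sbt charged, Tuesday's

In the earlier runs I read each Pdt as Sbt gone, and on that reading Sbt drained like a tank, with the fraction left falling as exp(−t/τ). That is a pseudo-first-order decay, and Sbt is the limiting reagent, with Ptn charged at 2.00 equivalents. From the last readings I took τ as 56.1 h in the summer run and 12.4 h in the dawn run. Their ratio, 4.52, stands near the ratio of c(Kat), 4.21, so I took τ as inversely proportional to c(Kat). The dusk run read 10.9 h. Against the dawn run, with c(Kat) allowed for, that gave me an activation energy of 38.5 kJ/mol.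

This put three rungs on the ladder, with my reckoned τ from the shortest up: Friday's at 90 °C had 10.2 h, Tuesday's at 60 °C had 10.7 h, and Friday's at 60 °C had 32.2 h. Friday's cool stretch of 12 h was shorter than its τ, so I expected 68.9% of the Sbt to be left at the change. Friday's hot stretch then held 2.74 time constants of its own, more than the 0.373 of its cool stretch.

I joined the two ends with one quantity, the lived constants N: elapsed time over τ, summed stretch by stretch, so that the fraction of Sbt left is reckoned as exp(−N). Friday's came to 3.12 and Tuesday's to 5.59. I therefore reckoned Pdt at 95.6% for Friday's and 99.6% for Tuesday's.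

The forecast also chose Tuesday's, but with lower figures than mine: 95% (82% to 99%) for Friday's and 99% (96% to 100%) for Tuesday's, adding of Friday's “The 90 °C stretch is extrapolated, and unseen catalyst loss is possible, so I shade this down.”

Tuesday's finished higher, with Pdt at 99.5% against 89.3% for Friday's.

    Imd4 ⇌ Kat + Pdt (K = 0.0245 M, k = 0.0272 /s, Ea = 92.0 kJ/mol, ΔH = −27.0 kJ/mol)
    Sbt + Kat → Imd (k = 0.581 /M/s, Ea = 38.0 kJ/mol)
    Ptn + Imd ⇌ Imd2 (K = 11.0 /M, k = 0.343 /M/s, Ea = 43.0 kJ/mol, ΔH = −90.0 kJ/mol)
    Imd3 → Imd4 (k = 1.43 /s, Ea = 84.0 kJ/mol)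
    Imd2 ⇌ Byp + Imd3 (K = 0.0820 M, k = 0.111 /s, Ea = 97.0 kJ/mol, ΔH = −19.0 kJ/mol)
    (constants at 60 °C)

At its end, Friday's held 76.3% of its catalyst as Imd4, the resting state, and 18.6% as free Kat. Tuesday's held 66.9% and 32.9%. Read back from the 11% of Sbt left, Friday's had lived 2.24 constants, fewer than my 3.12. Tuesday's, with 0.27% of its Sbt left, had lived 5.91 against my 5.59.

The data are simulated for substances that don't exist; scatter was added.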